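- north: substrate 0.20 M; first nucleophile 0.40 M; gas 14 mM (held); the very flask that is asked about, followed so far
- flask: substrate 0.20 M; first nucleophile 0.400 M; gas 14 mM (held); time 15 min

north run (percent of the substrate charged)

| time / min | target / % |
|---|---|
| 0.667 | 5.1 |
| 1.33 | 9.5 |
| 3.00 | 16.5 |
| 8.00 | 25.4 |

(each reading ± 0.3 percentage points)

- at the start none of the gas is in solution

- alder: doubling the saturation concentration of gas, all else as stated
- elm: doubling the amount of first nucleophile, all else as stated
- maple: doubling the transfer coefficient of the gas, all else as stated

1. the target standing at 15 min, as a percentage of the substrate charged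
2. the change that raises the amount of target at 15 min, in percent of the substrate charged most ("none" if none brings more than 2 percentage points) (alder / elm / maple / none)
3. amount of target at 15 min, in percent of the substrate charged, after maple

The slowing of the north run is what I read first, leaving concentrations aside and taking the rate at which target appears, as a fraction of the charge, over each interval between readings. It starts at 0.0765 min⁻¹ and then reads 0.0664 min⁻¹, 0.0419 min⁻¹ and 0.0178 min⁻¹, so it falls by factors of 1.15, 1.58 and 2.35 over lengthening intervals. What slows it I cannot see from these readings, but if equal stretches of time cut the rate by equal factors, as in a pseudo-first-order decay, my reckoning for this flask needs one number, taken between the middles of the first and last intervals: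

half-life of the rate, the time in which it halves = ln(2) × 5.17 min / ln(4.30) = 2.46 min

rate at 8.00 min = 0.00879 min⁻¹

gain up to 15 min = 0.00879 min⁻¹ × 2.46 min / ln(2) × (1 − 0.139) = 2.7 percentage points

target at 15 min = 25.4% + 2.7 points = 28.1%

The forecast is lower than my figure, at 27.2%; it names alder as the best change, holding that “Doubling saturation then helps most”, and gives 30% after maple.

This flask gives 28.9%. The best change is elm, at 8.4 points, while alder moves the target by −9.2 points and maple by −4 points, to 24.9%, and beside the target's 28.9% stands 58.4% of other capture product.

    substrate ⇌ intermediate (K = 0.00555, k = 0.381 min⁻¹)
    first nucleophile + intermediate → target (k = 60.3 M⁻¹ min⁻¹)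
    second nucleophile + intermediate → other capture product (k = 3490 M⁻¹ min⁻¹)
    gas ⇌ second nucleophile, rate k4*(csat - [second nucleophile]) (kL = 1.52 min⁻¹)
    2 first nucleophile → self-condensation product (k = 0.270 M⁻¹ min⁻¹)

Carried on without end, the half-life puts the ceiling of my curve at 28.5%, which is lower than the 28.9% this flask holds at 15 min and the 29.9% it holds at 30.0 min, so after 8.00 min the rate in this flask falls more slowly than that half-life says.

In the neighbour flask with 0.050 M of substrate, the same half-life gives the same curve in percent, 28.1% at 15 min. The computed neighbour gives 24.8%, with 66.7% as other capture product.

The earlier runs and the new flask stem from a simulated flask with constants of no real substance; scatter was added.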